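If Uj at the end of a flask follows from how fast a slow step draws down Eb, then I expected one number from the violet run to serve both new flasks.

all flasks: Qi 10 mM

| run | Eb | Ry | remark | time |
|---|---|---|---|---|
| violet | 7.4 mM | 1.5 mM | run made earlier |  |
| birch | 11.0 mM | 2.5 mM |  | 100 min |
| larch | 11.0 mM | 1.5 mM |  | 50 min |

violet run (percent of the Qi charged)

| time / min | Uj / % | Qi / % |
|---|---|---|
| 1.33 | 2 | 13 |
| 3.00 | 3 | 5 |
| 4.00 | 5 | 0 |
| 6.00 | 9 | 0 |
| 8.00 | 15 | 3 |
| 10.0 | 16 | 0 |

(each reading ± 1.5 percentage points)

- no earlier run changes the charge of Ry; that part of a forecast is a guess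

1. which of the two ends with the higher amount of Uj, in percent of the Qi charged ("neither" if they lie within 2 percentage points) (birch / larch / neither)
2. Uj at the end, in percent of the Qi charged, birch
3. Uj at the end, in percent of the Qi charged, larch

I asked first where Qi went. In the violet run Qi read 0% at 4.00 min while Uj read 5%, so I took Qi to sit in an unseen form, from which Uj came slowly.

Then I asked how fast that step ran. From the first violet reading to the last, Uj rose by 0.0161 min⁻¹ as a fraction of the Qi charged. Counting one Eb per Uj, I put the average of unused Eb in violet at 6.50 mM over that stretch. Violet has one Eb charge, so I could only assume that the rate follows the Eb still unused. That gives my Eb clock λ, the pseudo-first-order share of unused Eb taken per minute, 0.0248 min⁻¹. Uj, as a fraction of Qi, is then the charge ratio Eb/Qi times 1 − exp(−λt).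

Larch has violet's Ry, so I kept λ for larch, and the ratio 1.10 gives 78.2% at 50 min.

Last, I asked whether birch meets a ceiling. In birch, Qi at 10 mM is below Eb at 11.0 mM, so I counted Qi as the limiting reagent. Leaving aside birch's untested extra Ry, λ gives 101% at 100 min, which is past the Qi charged, so my reckoning for birch stopped at the Qi charged, above my larch figure.

The forecast chose birch, but stood below my figures: 88% (70% to 100%) for birch and 64% (48% to 86%) for larch, calling the slow formation of Uj “the one that sets the yield”.

The flask gave birch: birch 96.5%, larch 75.3%.

    Qi + Ry → Ry + Ux (k = 1600 M⁻¹ min⁻¹)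
    Ry + Ux ⇌ Ry.Ux (K = 1200 M⁻¹, k = 150 M⁻¹ min⁻¹)
    Eb + Ry.Ux → Ry + Uj (k = 37.0 M⁻¹ min⁻¹)
    Eb ⇌ Kj (K = 0.600, k = 0.190 min⁻¹)

In larch at 50.0 min, unused Eb stood in two forms, free Eb at 19.2% of its charge and Kj at 1.35 mM, together 3.47 mM. For larch the Eb clock gave 3.18 mM unused, less than that, and my larch figure stood 2.9 percentage points above the flask.

For a neighbour flask, larch read at 30 min, the clock gives Uj at 57.7%; the flask gave 57.2%.

(The runs stem from a simulated flask on assumed constants; scatter was added.)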